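The route rests on cutting the O–C6 bond of the 1,2-dioxane ring (O–O–C3–C4–C5–C6, numbered from carboxyl C1). C3–C8, with the C6 methyl and the C6 oxygen, form the carbon–oxygen skeleton of (R)-linalool. C6, C7, C8 and that oxygen are therefore tied into a 2-methyloxetane. Precursor 16 carries this oxetane, a C3 hydroperoxide and a vinyl group as masked C1. On acid activation the hydroperoxide displaces the oxetane oxygen at tertiary C6 with inversion. This single operation closes the dioxane, sets the quaternary centre and frees C8–OH. The side chain, a Sharpless-derived vinyl epoxide, is then joined by cross-metathesis and diimide reduction.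

Key step: step 9

Remark: locants C1–C12 are those of target 29, counted from the carboxyl carbon, and are used for all intermediates. (−)-Ipc2BOMe means the borinate derived from (+)-α-pinene. C1 is carried as the free acid from step 11 onwards, so no ester has to be made or cleaved next to the peroxide.

Step 1
Reactants: 1 (R)-(−)-linalool
Product: 3 (3R)-3,7-dimethyloct-6-ene-1,3-diol, via B-alkyl-9-BBN adduct 2 (not isolated)
Conditions: 9-BBN (1.5 equiv), THF, 0 °C → rt; then aq NaOH, 30% H2O2, 0 °C → rt
Reagents that add atoms: hydrogen peroxide, OO; 9-borabicyclo[3.3.1]nonane, B1C2CCCC1CCC2 (its boron and carbon atoms stay only in 2)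
Why: Hydroboration–oxidation, in which 9-BBN should add anti-Markovnikov to the monosubstituted vinyl group much faster than to the trisubstituted alkene, and the C6 carbinol centre of 1 is not involved.

Step 2
Reactants: 3 (3R)-3,7-dimethyloct-6-ene-1,3-diol
Product: 5 (2R)-2-methyl-2-(4-methylpent-3-en-1-yl)oxetane, via primary monotosylate 4 (not isolated)
Conditions: n-BuLi (1.0 equiv), THF, 0 °C; TsCl (1.0 equiv), 0 °C; n-BuLi (1.05 equiv), 0 → 60 °C
Reagents that add atoms: p-toluenesulfonyl chloride, Cc1ccc(cc1)S(=O)(=O)Cl (its atoms stay only in 4)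
Why: Selective sulfonylation of the primary alkoxide and intramolecular Williamson etherification (4-exo-tet) by the tertiary alkoxide should close the oxetane, and because the C6–O bond is never broken the configuration of 1 is kept.

Step 3
Reactants: 5 (2R)-2-methyl-2-(4-methylpent-3-en-1-yl)oxetane
Product: 6 3-[(2R)-2-methyloxetan-2-yl]propanal
Conditions: O3, CH2Cl2, −78 °C; then Me2S, −78 °C → rt
Reagents that add atoms: ozone, [O-][O+]=O
Why: Ozonolysis with reductive work-up cleaves the only C=C bond, while the oxetane is inert to ozone and dimethyl sulfide under these neutral conditions.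

Step 4
Reactants: 6 3-[(2R)-2-methyloxetan-2-yl]propanal; 7 trans-2-butene
Product: 11 (3S,4R)-3-methyl-6-[(2R)-2-methyloxetan-2-yl]hex-1-en-4-ol, via (E)-crotylpotassium 8 (not isolated), via (E)-crotyldiisopinocampheylborane 9 (not isolated), via borinate ester 10 (not isolated)
Conditions: 7, KOtBu, n-BuLi, THF, −78 → −45 °C; (−)-Ipc2BOMe, −78 °C; BF3·OEt2 (1.0 equiv to the ate complex), −78 °C; 6, −78 °C; then aq NaOH, H2O2, 0 °C → rt
Reagents that add atoms: (−)-B-methoxydiisopinocampheylborane, COB([C@@H]1C[C@@H]2C[C@H]([C@H]1C)C2(C)C)[C@@H]1C[C@@H]2C[C@H]([C@H]1C)C2(C)C (its atoms stay only in 9 and 10); potassium tert-butoxide, CC(C)(C)[O-].[K+] (potassium stays only in 8)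
Why: Brown asymmetric crotylboration through a closed chair (Zimmerman–Traxler) transition state, in which the E geometry of 9 sets the anti C2/C3 relation and the isopinocampheyl groups from (+)-α-pinene direct addition to the Si face of 6, setting the carbinol carbon C3 as R and C2 as S irrespective of the remote C6 centre.

Step 5
Reactants: 11 (3S,4R)-3-methyl-6-[(2R)-2-methyloxetan-2-yl]hex-1-en-4-ol
Product: 12 (3S,4R)-3-methyl-6-[(2R)-2-methyloxetan-2-yl]hex-1-en-4-yl methanesulfonate
Conditions: MsCl, Et3N, CH2Cl2, 0 °C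
Reagents that add atoms: methanesulfonyl chloride, CS(=O)(=O)Cl
Why: O-Sulfonylation under basic conditions leaves the C3–O bond, the oxetane and the vinyl group untouched.

Step 6
Reactants: 13 2,3-dimethylbut-2-ene
Product: 14 2-methoxypropan-2-yl hydroperoxide
Conditions: O3, MeOH–CH2Cl2, −78 °C; kept and used as a solution
Reagents that add atoms: ozone, [O-][O+]=O; methanol, CO
Why: Ozonolysis in a participating solvent (Criegee mechanism), in which methanol traps acetone O-oxide as the hydroperoxy ketal, a base-stable and acid-labile equivalent of the HOO− anion.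

Step 7
Reactants: 12 (3S,4R)-3-methyl-6-[(2R)-2-methyloxetan-2-yl]hex-1-en-4-yl methanesulfonate; 14 2-methoxypropan-2-yl hydroperoxide
Product: 15 (2R)-2-{(3S,4S)-3-[(2-methoxypropan-2-yl)peroxy]-4-methylhex-5-en-1-yl}-2-methyloxetane
Conditions: CsOH·H2O, DMF, 0 °C → rt
Reagents that add atoms: none
Why: SN2 alkylation of a peroxy anion, a strong α-effect nucleophile of low basicity, should displace the mesylate with inversion and turn the (3R)-anti sulfonate into the (3S)-syn peroxide, while the oxetane is inert to base.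

Step 8
Reactants: 15 (2R)-2-{(3S,4S)-3-[(2-methoxypropan-2-yl)peroxy]-4-methylhex-5-en-1-yl}-2-methyloxetane
Product: 16 (2R)-2-[(3S,4S)-3-hydroperoxy-4-methylhex-5-en-1-yl]-2-methyloxetane
Conditions: PPTS (cat.), MeOH, 0 °C
Reagents that add atoms: none
Why: Acid-catalysed transketalisation of the very labile monoperoxy ketal frees the hydroperoxide under conditions too mild to activate the oxetane, and no stereocentre is touched.

Step 9
Reactants: 16 (2R)-2-[(3S,4S)-3-hydroperoxy-4-methylhex-5-en-1-yl]-2-methyloxetane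
Product: 17 2-{(3S,6S)-6-[(2S)-but-3-en-2-yl]-3-methyl-1,2-dioxan-3-yl}ethan-1-ol
Conditions: TMSOTf (0.1–0.2 equiv), CH2Cl2, −78 → −40 °C; Et3N, then aq NaHCO3
Reagents that add atoms: none
Why: The silyl triflate, or the triflic acid it releases on contact with the OOH group, binds the oxetane oxygen and polarises the tertiary C6–O bond, and the terminal oxygen of the C3 hydroperoxide attacks C6 opposite to the departing oxygen, so that ring strain is released and C8–OH is set free. The closest known reaction type is the acid-promoted intramolecular opening of 2,2-disubstituted oxetanes by hydroperoxides, documented for 5-exo and 6-exo closures. The 1,2-dioxane (O–O–C3–C4–C5–C6) closes in the 6-exo-tet mode. The only new stereocentre, quaternary C6, is controlled by the oxetane configuration inherited from 1, which backside substitution inverts, while C2 and C3 are spectators. The step needs attack at tertiary C6 and not at primary C8, which is secured by the larger positive charge at C6 and by the eight-membered ring that attack at C8 would demand. It also needs substitution without a free cation, which the short tether, the low temperature and the non-ionising solvent should secure.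

Step 10
Reactants: 17 2-{(3S,6S)-6-[(2S)-but-3-en-2-yl]-3-methyl-1,2-dioxan-3-yl}ethan-1-ol
Product: 18 (3S,6S)-3-(2-bromoethyl)-6-[(2S)-but-3-en-2-yl]-3-methyl-1,2-dioxane
Conditions: CBr4, then PPh3 in portions, CH2Cl2, 0 °C
Reagents that add atoms: carbon tetrabromide, BrC(Br)(Br)Br
Why: Appel reaction at an unhindered primary alcohol, with the phosphine added last so that it is consumed by CBr4 and does not meet the dialkyl peroxide.

Step 11
Reactants: 18 (3S,6S)-3-(2-bromoethyl)-6-[(2S)-but-3-en-2-yl]-3-methyl-1,2-dioxane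
Product: 20 (2R)-2-[(3S,6S)-6-(2-bromoethyl)-6-methyl-1,2-dioxan-3-yl]propanoic acid, via bromo aldehyde 19 (not isolated)
Conditions: O3, MeCN–H2O (9:1), 0 °C; N2 purge; then NaClO2, NaH2PO4, 0 °C → rt
Reagents that add atoms: ozone, [O-][O+]=O; sodium chlorite, [Na+].[O-]Cl=O
Why: Ozonolysis in aqueous solvent, where water converts the carbonyl oxide directly into the aldehyde, is followed in the same flask by Pinnick-type chlorite oxidation with the liberated hydrogen peroxide as hypochlorite scavenger, so the epimerisable β-peroxy aldehyde 19 is consumed at pH 4–5 without being handled and C2 keeps its configuration.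

Step 12
Reactants: 20 (2R)-2-[(3S,6S)-6-(2-bromoethyl)-6-methyl-1,2-dioxan-3-yl]propanoic acid
Product: 21 (2R)-2-[(3S,6S)-6-ethenyl-6-methyl-1,2-dioxan-3-yl]propanoic acid
Conditions: KOtBu (2.5 equiv), THF, 0 °C; work-up at pH 4–5
Reagents that add atoms: none
Why: E2 dehydrobromination with a hindered alkoxide, in which the first equivalent forms the carboxylate and thereby shields C2–H from deprotonation, so that E1cB opening of the dioxane is blocked.

Step 13
Reactants: 22 dihydro-β-ionone
Product: 23 ethyl (2E)-3-methyl-5-(2,6,6-trimethylcyclohex-1-en-1-yl)pent-2-enoate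
Conditions: (EtO)2P(O)CH2CO2Et, NaH, THF, 0 °C → reflux; chromatography
Reagents that add atoms: triethyl phosphonoacetate, CCOC(=O)CP(=O)(OCC)OCC
Why: Horner–Wadsworth–Emmons olefination of a methyl ketone should favour the E enoate, and the minor Z isomer is removed by chromatography.

Step 14
Reactants: 23 ethyl (2E)-3-methyl-5-(2,6,6-trimethylcyclohex-1-en-1-yl)pent-2-enoate
Product: 24 (2E)-3-methyl-5-(2,6,6-trimethylcyclohex-1-en-1-yl)pent-2-en-1-ol
Conditions: DIBAL-H (2.2 equiv), CH2Cl2, −78 °C; Rochelle salt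
Reagents that add atoms: none
Why: 1,2-Reduction of the enoate with DIBAL-H gives the allylic alcohol with the alkene geometry unchanged.

Step 15
Reactants: 24 (2E)-3-methyl-5-(2,6,6-trimethylcyclohex-1-en-1-yl)pent-2-en-1-ol
Product: 25 {(2S,3S)-3-methyl-3-[2-(2,6,6-trimethylcyclohex-1-en-1-yl)ethyl]oxiran-2-yl}methanol
Conditions: Ti(OiPr)4 (cat.), L-(+)-DET (cat.), t-BuOOH, 4 Å MS, CH2Cl2, −20 °C
Reagents that add atoms: tert-butyl hydroperoxide, CC(C)(C)OO
Why: Sharpless asymmetric epoxidation, in which titanium binds the allylic alcohol so that only the C9=C10 alkene and not the tetrasubstituted ring alkene reacts, and L-(+)-tartrate delivers oxygen to the face that gives the (2S,3S)-epoxy alcohol, which sets C9 and C10 of the target.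

Step 16
Reactants: 25 {(2S,3S)-3-methyl-3-[2-(2,6,6-trimethylcyclohex-1-en-1-yl)ethyl]oxiran-2-yl}methanol
Product: 26 (2R,3S)-3-methyl-3-[2-(2,6,6-trimethylcyclohex-1-en-1-yl)ethyl]oxirane-2-carbaldehyde
Conditions: Dess–Martin periodinane, NaHCO3, CH2Cl2, 0 °C
Reagents that add atoms: none
Why: Buffered Dess–Martin oxidation stops at the aldehyde and tolerates the acid-sensitive epoxide and the ring alkene, the change of descriptor at C9 being only a change of CIP priority.

Step 17
Reactants: 26 (2R,3S)-3-methyl-3-[2-(2,6,6-trimethylcyclohex-1-en-1-yl)ethyl]oxirane-2-carbaldehyde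
Product: 27 (2S,3S)-3-ethenyl-2-methyl-2-[2-(2,6,6-trimethylcyclohex-1-en-1-yl)ethyl]oxirane
Conditions: Ph3PCH3Br, NaHMDS, THF, −78 → 0 °C
Reagents that add atoms: methyltriphenylphosphonium bromide, C[P+](c1ccccc1)(c1ccccc1)c1ccccc1.[Br-]
Why: Wittig methylenation of an epoxy aldehyde at low temperature is a standard entry to vinyl epoxides and does not disturb the oxirane carbons.

Step 18
Reactants: 21 (2R)-2-[(3S,6S)-6-ethenyl-6-methyl-1,2-dioxan-3-yl]propanoic acid; 27 (2S,3S)-3-ethenyl-2-methyl-2-[2-(2,6,6-trimethylcyclohex-1-en-1-yl)ethyl]oxirane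
Product: 28 (2R)-2-[(3S,6S)-6-methyl-6-{(E)-2-[(2S,3S)-3-methyl-3-[2-(2,6,6-trimethylcyclohex-1-en-1-yl)ethyl]oxiran-2-yl]ethenyl}-1,2-dioxan-3-yl]propanoic acid
Conditions: Hoveyda–Grubbs II (10 mol %), 27 (2–3 equiv), 1,4-benzoquinone (cat.), CH2Cl2, 40 °C
Reagents that add atoms: none
Why: Olefin cross-metathesis between a vinyl epoxide and a vinyl group on a fully substituted carbon that does not homodimerise, so that an excess of 27 should drive selective cross-coupling while the dialkyl peroxide, the acid and the tetrasubstituted alkene stay inert to the ruthenium carbene and the geometry of the new alkene is of no consequence.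

Step 19
Reactants: 28 (2R)-2-[(3S,6S)-6-methyl-6-{(E)-2-[(2S,3S)-3-methyl-3-[2-(2,6,6-trimethylcyclohex-1-en-1-yl)ethyl]oxiran-2-yl]ethenyl}-1,2-dioxan-3-yl]propanoic acid
Product: 29 (2R)-2-[(3S,6R)-6-methyl-6-{2-[(2S,3S)-3-methyl-3-[2-(2,6,6-trimethylcyclohex-1-en-1-yl)ethyl]oxiran-2-yl]ethyl}-1,2-dioxan-3-yl]propanoic acid (CNP0204283.1)
Conditions: 2-nitrobenzenesulfonylhydrazide (excess, in portions), Et3N, CH2Cl2, rt; work-up at pH 5
Reagents that add atoms: none
Why: Diimide reduction transfers hydrogen in a concerted way to the disubstituted C7=C8 alkene only and, unlike catalytic hydrogenation, leaves the O–O bond, the epoxide and the tetrasubstituted alkene intact, the change of the C6 descriptor from S to R being only a change of CIP priority.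

Compound list
1 | (R)-(−)-linalool | C[C@](O)(C=C)CCC=C(C)C | starting material
2 | B-alkyl-9-BBN adduct of 1 (not isolated) | C[C@](O)(CCB1C2CCCC1CCC2)CCC=C(C)C | intermediate
3 | (3R)-3,7-dimethyloct-6-ene-1,3-diol | C[C@](O)(CCO)CCC=C(C)C | intermediate
4 | (3R)-3-hydroxy-3,7-dimethyloct-6-en-1-yl 4-methylbenzenesulfonate (not isolated) | C[C@](O)(CCOS(=O)(=O)c1ccc(C)cc1)CCC=C(C)C | intermediate
5 | (2R)-2-methyl-2-(4-methylpent-3-en-1-yl)oxetane | C[C@]1(CCO1)CCC=C(C)C | intermediate
6 | 3-[(2R)-2-methyloxetan-2-yl]propanal | C[C@]1(CCO1)CCC=O | intermediate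
7 | trans-2-butene | C/C=C/C | starting material
8 | (E)-crotylpotassium (not isolated) | C/C=C/[CH2-].[K+] | intermediate
9 | (E)-crotyldiisopinocampheylborane from (+)-α-pinene (not isolated) | C/C=C/CB([C@@H]1C[C@@H]2C[C@H]([C@H]1C)C2(C)C)[C@@H]1C[C@@H]2C[C@H]([C@H]1C)C2(C)C | intermediate
10 | diisopinocampheylborinate ester of 11 (not isolated) | C[C@]1(CCO1)CC[C@H]([C@@H](C)C=C)OB([C@@H]1C[C@@H]2C[C@H]([C@H]1C)C2(C)C)[C@@H]1C[C@@H]2C[C@H]([C@H]1C)C2(C)C | intermediate
11 | (3S,4R)-3-methyl-6-[(2R)-2-methyloxetan-2-yl]hex-1-en-4-ol | C[C@]1(CCO1)CC[C@H]([C@@H](C)C=C)O | intermediate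
12 | (3S,4R)-3-methyl-6-[(2R)-2-methyloxetan-2-yl]hex-1-en-4-yl methanesulfonate | C[C@]1(CCO1)CC[C@H]([C@@H](C)C=C)OS(C)(=O)=O | intermediate
13 | 2,3-dimethylbut-2-ene | CC(C)=C(C)C | starting material
14 | 2-methoxypropan-2-yl hydroperoxide | COC(C)(C)OO | intermediate
15 | (2R)-2-{(3S,4S)-3-[(2-methoxypropan-2-yl)peroxy]-4-methylhex-5-en-1-yl}-2-methyloxetane | C[C@]1(CCO1)CC[C@@H]([C@@H](C)C=C)OOC(C)(C)OC | intermediate
16 | (2R)-2-[(3S,4S)-3-hydroperoxy-4-methylhex-5-en-1-yl]-2-methyloxetane | C[C@]1(CCO1)CC[C@@H]([C@@H](C)C=C)OO | intermediate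
17 | 2-{(3S,6S)-6-[(2S)-but-3-en-2-yl]-3-methyl-1,2-dioxan-3-yl}ethan-1-ol | OCC[C@]1(C)CC[C@@H]([C@@H](C)C=C)OO1 | intermediate
18 | (3S,6S)-3-(2-bromoethyl)-6-[(2S)-but-3-en-2-yl]-3-methyl-1,2-dioxane | BrCC[C@]1(C)CC[C@@H]([C@@H](C)C=C)OO1 | intermediate
19 | (2R)-2-[(3S,6S)-6-(2-bromoethyl)-6-methyl-1,2-dioxan-3-yl]propanal (not isolated) | BrCC[C@]1(C)CC[C@@H]([C@@H](C)C=O)OO1 | intermediate
20 | (2R)-2-[(3S,6S)-6-(2-bromoethyl)-6-methyl-1,2-dioxan-3-yl]propanoic acid | BrCC[C@]1(C)CC[C@@H]([C@@H](C)C(=O)O)OO1 | intermediate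
21 | (2R)-2-[(3S,6S)-6-ethenyl-6-methyl-1,2-dioxan-3-yl]propanoic acid | C=C[C@]1(C)CC[C@@H]([C@@H](C)C(=O)O)OO1 | intermediate
22 | dihydro-β-ionone | CC(=O)CCC1=C(C)CCCC1(C)C | starting material
23 | ethyl (2E)-3-methyl-5-(2,6,6-trimethylcyclohex-1-en-1-yl)pent-2-enoate | CCOC(=O)/C=C(\C)CCC1=C(C)CCCC1(C)C | intermediate
24 | (2E)-3-methyl-5-(2,6,6-trimethylcyclohex-1-en-1-yl)pent-2-en-1-ol | OC/C=C(\C)CCC1=C(C)CCCC1(C)C | intermediate
25 | {(2S,3S)-3-methyl-3-[2-(2,6,6-trimethylcyclohex-1-en-1-yl)ethyl]oxiran-2-yl}methanol | CC1=C(CC[C@]2(C)O[C@H]2CO)C(C)(C)CCC1 | intermediate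
26 | (2R,3S)-3-methyl-3-[2-(2,6,6-trimethylcyclohex-1-en-1-yl)ethyl]oxirane-2-carbaldehyde | CC1=C(CC[C@]2(C)O[C@H]2C=O)C(C)(C)CCC1 | intermediate
27 | (2S,3S)-3-ethenyl-2-methyl-2-[2-(2,6,6-trimethylcyclohex-1-en-1-yl)ethyl]oxirane | CC1=C(CC[C@]2(C)O[C@H]2C=C)C(C)(C)CCC1 | intermediate
28 | (E)-7,8-didehydro derivative of the target (cross-metathesis product) | CC1=C(CC[C@]2(C)O[C@H]2/C=C/[C@]2(C)CC[C@@H]([C@@H](C)C(=O)O)OO2)C(C)(C)CCC1 | intermediate
29 | CNP0204283.1, (2R,3S,6R,9S,10S) | CC1=C(CC[C@]2(C)O[C@H]2CC[C@]2(C)CC[C@@H]([C@@H](C)C(=O)O)OO2)C(C)(C)CCC1 | target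

Total step count: 19.
Longest linear sequence: 13 steps (steps 1–5, 7–12, 18, 19).

Steps most likely to fail

Step 9. The activated C6–O bond may ionise before the peroxide oxygen arrives. That would erode the inversion or end in proton loss, and the acid may also trigger Hock-type cleavage of the secondary hydroperoxide. The fallback exchanges the roles of the two termini and sets out from mesylate 12. Intermolecular perhydrolysis of the oxetane uses a large excess of ethereal H2O2 and a catalytic Lewis acid. This is a known opening of 2,2-disubstituted oxetanes at the tertiary carbon with inversion. It should give (3S,4R,7S)-7-hydroperoxy-9-hydroxy-3,7-dimethylnon-1-en-4-yl methanesulfonate F1. KOtBu with 18-crown-6 in THF at 0 °C then deprotonates only the hydroperoxide, which closes the ring by 6-exo-tet SN2 at C3. Both inversions are the same as in steps 7 and 9, so the sequence comes back to the route at 17.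

Step 7. E2 loss of the sulfonate towards the conjugated diene is a risk because C2–H is allylic. Substitution at the β-branched secondary carbon may also be slow. The fallback is a double inversion through a halide and sets out from aldehyde 6. Crotylboration uses (Z)-crotyldiisopinocampheylborane F2, made from cis-2-butene and (+)-Ipc2BOMe. After oxidative work-up it should give the syn alcohol (3S,4S)-3-methyl-6-[(2R)-2-methyloxetan-2-yl]hex-1-en-4-ol F3. Appel bromination (CBr4, PPh3) inverts C3 to give (2R)-2-[(3R,4S)-3-bromo-4-methylhex-5-en-1-yl]-2-methyloxetane F4. Secondary bromides are established substrates for alkylation of 14 with CsOH in DMF, and the softer leaving group allows a lower temperature. This alkylation inverts C3 again, and the sequence comes back to the route at 15.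

Step 18. Turnover may be slow at the vinyl group on quaternary C6, and 27 may undergo self-metathesis. The allylic epoxide may also be opened by the carboxylic acid or by ruthenium residues. The fallback forms C8–C9 instead of C7=C8 and installs the epoxide last. It sets out from 21 and 22.
- Vinyl iodide partner: the kinetic enolate of 22 (LDA, then ClP(O)(OEt)2) gives the enol phosphate F5. Elimination with LDA gives 2-(but-3-yn-1-yl)-1,3,3-trimethylcyclohex-1-ene F6. Zirconium-catalysed carboalumination (Me3Al, Cp2ZrCl2) gives the (E)-alkenylalane F7, and iodinolysis gives the (E)-vinyl iodide F8.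
- Borane partner and coupling: hydroboration of 21, as its potassium salt, with 9-BBN gives the B-alkylborane F9. B-alkyl Suzuki–Miyaura coupling with F8 (PdCl2(dppf), Cs2CO3, DMF–H2O, rt) should give the (E)-9,10-alkene F10 with retention of geometry.
- Epoxidation: Shi epoxidation with the L-fructose-derived ketone (Oxone, K2CO3 buffer, 0 °C) should epoxidise the trisubstituted alkene from the face that gives the (9S,10S)-epoxide. The hindered tetrasubstituted ring alkene should react more slowly. The sequence comes back to the route at 29.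

Further compounds
F1 | step 9 | (3S,4R,7S)-7-hydroperoxy-9-hydroxy-3,7-dimethylnon-1-en-4-yl methanesulfonate | OCC[C@@](C)(OO)CC[C@H]([C@@H](C)C=C)OS(C)(=O)=O
F2 | step 7 | (Z)-crotyldiisopinocampheylborane from (−)-α-pinene | C/C=C\CB([C@H]1C[C@H]2C[C@@H]([C@@H]1C)C2(C)C)[C@H]1C[C@H]2C[C@@H]([C@@H]1C)C2(C)C
F3 | step 7 | (3S,4S)-3-methyl-6-[(2R)-2-methyloxetan-2-yl]hex-1-en-4-ol | C[C@]1(CCO1)CC[C@@H]([C@@H](C)C=C)O
F4 | step 7 | (2R)-2-[(3R,4S)-3-bromo-4-methylhex-5-en-1-yl]-2-methyloxetane | C[C@]1(CCO1)CC[C@H]([C@@H](C)C=C)Br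
F5 | step 18 | diethyl 4-(2,6,6-trimethylcyclohex-1-en-1-yl)but-1-en-2-yl phosphate | C=C(CCC1=C(C)CCCC1(C)C)OP(=O)(OCC)OCC
F6 | step 18 | 2-(but-3-yn-1-yl)-1,3,3-trimethylcyclohex-1-ene | C#CCCC1=C(C)CCCC1(C)C
F7 | step 18 | dimethyl[(1E)-2-methyl-4-(2,6,6-trimethylcyclohex-1-en-1-yl)but-1-en-1-yl]alane | C[Al](C)/C=C(\C)CCC1=C(C)CCCC1(C)C
F8 | step 18 | 2-[(3E)-4-iodo-3-methylbut-3-en-1-yl]-1,3,3-trimethylcyclohex-1-ene | I/C=C(\C)CCC1=C(C)CCCC1(C)C
F9 | step 18 | (2R)-2-{(3S,6R)-6-[2-(9-borabicyclo[3.3.1]nonan-9-yl)ethyl]-6-methyl-1,2-dioxan-3-yl}propanoic acid | B1(C2CCCC1CCC2)CC[C@]3(C)CC[C@@H]([C@@H](C)C(=O)O)OO3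
F10 | step 18 | (2R)-2-{(3S,6R)-6-methyl-6-[(3E)-4-methyl-6-(2,6,6-trimethylcyclohex-1-en-1-yl)hex-3-en-1-yl]-1,2-dioxan-3-yl}propanoic acid | CC1=C(CC/C(C)=C/CC[C@]2(C)CC[C@@H]([C@@H](C)C(=O)O)OO2)C(C)(C)CCC1
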